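**Retrosynthetic overview**

- Target ⇒ 4α-acetoxy-3α-ol: the last bond formed is the C3–O angelate ester bond.
- 4α-Acetoxy-3α-ol ⇒ cis-fused eudesm-3-en-8-one: both ring A C–O bonds come from a Woodward syn-dioxygenation that puts the oxygens on the concave face and the acetate on the tertiary C4.
- Enone ⇒ bis(enol triflate) of the cis-decalin-3,9-dione: a palladium/norbornene C–N relay moves the ring B carbonyl from C9 to C8 and reduces the C3 triflate to the C3=C4 alkene.
- Dione ⇒ (S)-carvotanacetone + (Z)-3-silyloxypenta-1,3-diene (Diels–Alder): ring B comes intact from (S)-carvone, ring A is formed second and cis-fused, and C10 and C5 are set by the C7 isopropyl group.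

Assumption: eudesmane numbering is used (ring A = C1–C5 and C10, ring B = C5–C10, methyls on C4 and C10, isopropyl on C7), β means the face of the C10 methyl, and the target is taken exactly as the given SMILES, i.e. (3R,4S,5S,7R,10R) with a Z (angelate) ester.

**Route**

Step 1
Reactants: 1 (S)-(+)-carvone
Product: 2 (S)-carvotanacetone [(5S)-2-methyl-5-(propan-2-yl)cyclohex-2-en-1-one]
Conditions: H2 (1 atm), RhCl(PPh3)3 (2 mol %), toluene, rt
Reagents that add atoms: none
Why: Chemoselective homogeneous hydrogenation reduces the unhindered 1,1-disubstituted isopropenyl alkene and leaves the trisubstituted conjugated enone untouched, so the future C7 stereocentre is carried over unchanged from carvone.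

Step 2
Reactants: 3 pent-1-en-3-one
Product: 4 (Z)-3-(trimethylsilyloxy)penta-1,3-diene
Conditions: TMSCl, Et3N, DMF, 80 °C; distil
Reagents that add atoms: chlorotrimethylsilane, C[Si](C)(C)Cl
Why: Silyl enol ether formation under equilibrating conditions gives the 2-silyloxydiene mainly as the Z isomer, whose terminal methyl is "outside" so the diene can reach the s-cis form.

Step 3
Reactants: 2 (S)-carvotanacetone; 4 (Z)-3-(trimethylsilyloxy)penta-1,3-diene
Product: 6 5βH-eudesmane-3,9-dione (4α-methyl; 7β-isopropyl; 10β-methyl; cis-decalin), via silyl enol ether 5 (not isolated)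
Conditions: EtAlCl2 (0.3 equiv), toluene, −20 °C → rt; then 1 M HCl, THF, rt
Reagents that add atoms: none
Why: Lewis-acid-catalysed Diels–Alder reaction with "para" orientation (the methyl-bearing diene terminus bonds to the enone β-carbon) builds ring A as a cis-decalin; the diene adds to the enone face opposite the C7 isopropyl group, which sets the quaternary C10 methyl and the C5 hydrogen both cis to the isopropyl group, and acid then hydrolyses the silyl enol ether (the endo-derived C4 methyl centre is erased in step 4).

Step 4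
Reactants: 6 5βH-eudesmane-3,9-dione
Product: 7 5βH-eudesma-3,8-diene-3,9-diyl bis(trifluoromethanesulfonate) (7β-isopropyl; 10β-methyl)
Conditions: Tf2O (2.4 equiv), 2,6-di-tert-butyl-4-methylpyridine (2.6 equiv), CH2Cl2, 0 °C → rt
Reagents that add atoms: trifluoromethanesulfonic anhydride, O=S(=O)(OS(=O)(=O)C(F)(F)F)C(F)(F)F
Why: Enol triflate formation with Zaitsev-type proton loss gives the more substituted C3=C4 triflate at the ring A ketone, while the C9 ketone, blocked by the quaternary C10, can only enolise toward C8; no stereocentre is created and the C4 centre is removed.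

Step 5
Reactants: 7 bis(enol triflate)
Product: 9 5βH-eudesm-3-en-8-one (7β-isopropyl; 10β-methyl), via enamine 8 (not isolated)
Conditions: Pd(OAc)2 (10 mol %), P(4-MeOC6H4)3 (25 mol %), N-methylbicyclo[2.2.1]hept-2-ene-2-carboxamide (50 mol %), morpholin-4-yl benzoate (1.3 equiv), i-PrOH (5 equiv), Cs2CO3 (4 equiv), 1,4-dioxane, 90 °C; then AcOH/H2O/THF, rt
Reagents that add atoms: water, O (carbonyl oxygen of 9); morpholin-4-yl benzoate, O=C(ON1CCOCC1)c1ccccc1 (morpholine unit of 8 only)
Why: Proposed new method: a site-divergent palladium/norbornene relay on a bis(enol triflate), in which zerovalent palladium inserts into the C9–OTf bond, norbornene insertion and vinylic C8–H palladation give a palladacycle that is aminated at C8 by the N–O electrophile (through tetravalent palladium), norbornene is expelled from the crowded position next to the quaternary C10 and the C9–Pd bond is hydrogenolysed by isopropoxide-derived hydride, so that a C8–N bond (enamine 8, hydrolysed to the C8 ketone) replaces the C9 oxygen, while the tetrasubstituted C3–OTf, which has no vinylic ortho C–H and cannot form the palladacycle, is simply reduced to the C3–H alkene by the same palladium hydride; the closest known reaction type is the Catellani-type α-amination/ipso-hydrogenation of mono(alkenyl triflates) used for ketone 1,2-transposition, together with palladium-catalysed hydride reduction of enol triflates, and no stereocentre is formed or touched (C7 stays as set by carvone).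

Step 6
Reactants: 9 5βH-eudesm-3-en-8-one
Product: 12 4α-acetoxy-3α-hydroxy-5βH-eudesman-8-one, via iodo acetate 10 (not isolated), via acetoxonium ion 11 (not isolated)
Conditions: I2 (1.05 equiv), AgOAc (2.3 equiv), AcOH, rt, dark; then H2O (1.5 equiv), 50 °C
Reagents that add atoms: silver acetate, CC(=O)[O-].[Ag+] (both ring A oxygens and the acetyl carbons); water, O (acetyl carbonyl oxygen); iodine, [I][I] (iodine of 10 only)
Why: Woodward cis-hydroxylation, in which the reversibly formed iodonium ion on the β-face (the face of the angular methyl, away from ring B) is opened trans-diaxially by acetate at the tertiary C4 from the α-face, silver-assisted displacement of the 3β-iodide by the neighbouring acetate gives the cis-fused α-acetoxonium ion, and its hydrolysis through the hemiorthoester keeps the ester on the axial C4 oxygen and frees the equatorial C3 hydroxyl, so both C–O bonds end on the concave α-face (C3 R, C4 S) by double inversion; C7, now α to the ketone, is retained and is in any case the favoured equatorial β-isopropyl epimer of 12.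

Step 7
Reactants: 12 4α-acetoxy-3α-hydroxy-5βH-eudesman-8-one; 13 angelic acid [(Z)-2-methylbut-2-enoic acid]
Product: 15 (3R,4S,5S,7R,10R)-4-acetoxy-3-[(Z)-2-methylbut-2-enoyloxy]-5βH-eudesman-8-one (target), via mixed anhydride 14 (not isolated)
Conditions: 13, 2,4,6-Cl3C6H2COCl, Et3N, toluene, rt; then 12, 80 °C (no DMAP)
Reagents that add atoms: 2,4,6-trichlorobenzoyl chloride, O=C(Cl)c1c(Cl)cc(Cl)cc1Cl (aroyl group of 14 only)
Why: Yamaguchi mixed-anhydride esterification acylates the only free (secondary, equatorial) hydroxyl at the unshielded angeloyl carbonyl with retention at C3, and leaving out nucleophilic catalysts avoids Z→E isomerisation to the tiglate and base-induced acetyl migration.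

**Compound list**

1 | (S)-(+)-carvone | CC1=CC[C@@H](CC1=O)C(C)=C | starting material
2 | (S)-carvotanacetone, (5S)-2-methyl-5-(propan-2-yl)cyclohex-2-en-1-one | CC1=CC[C@@H](CC1=O)C(C)C | intermediate
3 | pent-1-en-3-one (ethyl vinyl ketone) | CCC(=O)C=C | starting material
4 | (Z)-3-(trimethylsilyloxy)penta-1,3-diene | C/C=C(\O[Si](C)(C)C)C=C | intermediate
5 | 3-(trimethylsilyloxy)-5βH-eudesm-2-en-9-one (4α-methyl, 7β-isopropyl, 10β-methyl; not isolated) | C[Si](C)(C)OC1=CC[C@]2(C)C(=O)C[C@@H](C(C)C)C[C@@H]2[C@@H]1C | intermediate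
6 | 5βH-eudesmane-3,9-dione (4α-methyl, 7β-isopropyl, 10β-methyl; cis-decalin) | O=C1CC[C@]2(C)C(=O)C[C@@H](C(C)C)C[C@@H]2[C@@H]1C | intermediate
7 | 5βH-eudesma-3,8-diene-3,9-diyl bis(trifluoromethanesulfonate) | CC1=C(OS(=O)(=O)C(F)(F)F)CC[C@]2(C)C(OS(=O)(=O)C(F)(F)F)=C[C@@H](C(C)C)C[C@H]12 | intermediate
8 | 8-(morpholin-4-yl)-5βH-eudesma-3,8-diene (enamine; not isolated) | CC1=CCC[C@]2(C)C=C(N3CCOCC3)[C@@H](C(C)C)C[C@H]12 | intermediate
9 | 5βH-eudesm-3-en-8-one (7β-isopropyl, 10β-methyl) | CC1=CCC[C@]2(C)CC(=O)[C@@H](C(C)C)C[C@H]12 | intermediate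
10 | 4α-acetoxy-3β-iodo-5βH-eudesman-8-one (not isolated) | I[C@H]1CC[C@]2(C)CC(=O)[C@@H](C(C)C)C[C@@H]2[C@]1(C)OC(C)=O | intermediate
11 | acetoxonium ion: 2-methyl-1,3-dioxolan-2-ylium cis-fused on the α-face at C3–C4 of 5βH-eudesman-8-one (not isolated) | CC1=[O+][C@@H]2CC[C@]3(C)CC(=O)[C@@H](C(C)C)C[C@@H]3[C@]2(C)O1 | intermediate
12 | 4α-acetoxy-3α-hydroxy-5βH-eudesman-8-one (4β-methyl, 7β-isopropyl, 10β-methyl) | O[C@@H]1CC[C@]2(C)CC(=O)[C@@H](C(C)C)C[C@@H]2[C@]1(C)OC(C)=O | intermediate
13 | angelic acid, (Z)-2-methylbut-2-enoic acid | C/C=C(/C)C(=O)O | starting material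
14 | angelic 2,4,6-trichlorobenzoic anhydride (not isolated) | C/C=C(/C)C(=O)OC(=O)c1c(Cl)cc(Cl)cc1Cl | intermediate
15 | (3R,4S,5S,7R,10R)-4-acetoxy-3-[(Z)-2-methylbut-2-enoyloxy]eudesman-8-one (4α-acetoxy-3α-angeloyloxy-5βH-eudesman-8-one) | C/C=C(/C)C(=O)O[C@@H]1CC[C@]2(C)CC(=O)[C@@H](C(C)C)C[C@@H]2[C@]1(C)OC(C)=O | target

**Step count and risks**

Total step count: 7. Longest linear sequence: 6 steps (steps 1, 3, 4, 5, 6, 7 from 1; step 2 is a one-step side branch).

Three steps most likely to fail:

Step 5 (the proposed new step). Risks are premature reduction of the C9 triflate before amination (no transposition), norbornene-derived side reactions at the tetrasubstituted C3 site, and slow C8 amination next to the isopropyl-bearing C7. The fallback uses known chemistry, sets out from 7 and comes back at 9. Both triflates are removed by palladium-catalysed formate reduction (Pd(OAc)2, PPh3, HCO2H, Bu3N, DMF, 60 °C) to give 5βH-eudesma-3,8-diene F1. The disubstituted C8=C9 bond is hydroborated with 9-BBN (THF, 50 °C), with boron going to C8, the carbon remote from the quaternary C10, and the trisubstituted C3=C4 bond reacting much more slowly; this gives the B-alkyl-9-BBN adduct F2. F2 is oxidised in the flask (NaOH, H2O2) to 5βH-eudesm-3-en-8α-ol F3, and Dess–Martin oxidation of F3 gives 9. The carbonyl is thus moved by hydroboration–oxidation instead of by C–H amination.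

Step 6. Risks are the face selectivity of the iodonium ion in the flexible cis-decalin and acetyl migration from the tertiary to the secondary oxygen in warm acetic acid. The fallback sets out from 9 and comes back at 12. Epoxidation with mCPBA (NaHCO3, CH2Cl2, 0 °C) on the β-face gives 3β,4β-epoxy-5βH-eudesman-8-one F4. Buffered acetolysis (AcOH, NaOAc, 60 °C) opens it trans-diaxially at the tertiary carbon to 4α-acetoxy-3β-hydroxy-5βH-eudesman-8-one F5, in which acetyl migration is geometrically impossible. Tf2O/pyridine (CH2Cl2, −20 °C) gives the 3β-triflate F6, and warming with water lets the antiperiplanar acetate displace the triflate to acetoxonium ion 11, whose hydrolysis gives 12. Oxygen is delivered by epoxidation instead of by iodine and silver.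

Step 7. Risks are the hindered secondary hydroxyl next to the quaternary C4, acetyl migration from O4 to O3 competing with acylation, and Z→E isomerisation of the angelate. The fallback sets out from 12 and comes back at 15. Methanolysis (K2CO3, MeOH, 0 °C) gives 3α,4α-dihydroxy-5βH-eudesman-8-one F7. Mixed anhydride 14 (conditions of step 7) acylates the only acylable, secondary hydroxyl to give 3α-angeloyloxy-4α-hydroxy-5βH-eudesman-8-one F8. The tertiary hydroxyl is then acetylated under Lewis-acid catalysis (Ac2O, Sc(OTf)3 5 mol %, MeCN, −20 °C) to give 15. The order of the two esterifications is reversed, so no migration-prone hydroxy acetate meets base.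

**Further compounds**

F1 | step 5 | 5βH-eudesma-3,8-diene (7β-isopropyl, 10β-methyl) | CC1=CCC[C@]2(C)C=C[C@@H](C(C)C)C[C@H]12
F2 | step 5 | 9-(5βH-eudesm-3-en-8α-yl)-9-borabicyclo[3.3.1]nonane | CC1=CCC[C@]2(C)C[C@H](B3C4CCCC3CCC4)[C@@H](C(C)C)C[C@H]12
F3 | step 5 | 5βH-eudesm-3-en-8α-ol | CC1=CCC[C@]2(C)C[C@H](O)[C@@H](C(C)C)C[C@H]12
F4 | step 6 | 3β,4β-epoxy-5βH-eudesman-8-one | O1[C@H]2CC[C@]3(C)CC(=O)[C@@H](C(C)C)C[C@@H]3[C@@]12C
F5 | step 6 | 4α-acetoxy-3β-hydroxy-5βH-eudesman-8-one | O[C@H]1CC[C@]2(C)CC(=O)[C@@H](C(C)C)C[C@@H]2[C@]1(C)OC(C)=O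
F6 | step 6 | 4α-acetoxy-8-oxo-5βH-eudesman-3β-yl trifluoromethanesulfonate | O=S(=O)(O[C@H]1CC[C@]2(C)CC(=O)[C@@H](C(C)C)C[C@@H]2[C@]1(C)OC(C)=O)C(F)(F)F
F7 | step 7 | 3α,4α-dihydroxy-5βH-eudesman-8-one | O[C@@H]1CC[C@]2(C)CC(=O)[C@@H](C(C)C)C[C@@H]2[C@]1(C)O
F8 | step 7 | 3α-angeloyloxy-4α-hydroxy-5βH-eudesman-8-one | C/C=C(/C)C(=O)O[C@@H]1CC[C@]2(C)CC(=O)[C@@H](C(C)C)C[C@@H]2[C@]1(C)O
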